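The plan rests on cutting all four C–S bonds of the bithiophene. The feature exploited is that C2–C5 of ring A (thiophene bearing the butynyl arm) and C2'–C5' of ring B (thiophene bearing CH2O) lie on one unbranched eight-carbon line already joined at C2–C2'. Deleting both sulfur atoms therefore leaves a conjugated tetrayne. In a single operation sodium sulfide puts both sulfurs back and closes both rings. The precursor is a C10 tetrayne ending in a diethyl acetal, the seed of the side-chain alkyne, and in a CH2O–TIPS group. The silyl ether is preferred to a free carbinol because it caps the polyyne sterically and saves a later protection.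

Key step: step 7

Assumption: the target has no stereochemical element; the tetrayne chain is numbered from C1 (CH2O carbon) to C10 (acetal carbon); every tri- and tetrayne is taken to be handled only as a dilute, degassed solution in the dark and never evaporated to dryness.

Step 1
Reactants: 1 propargyl alcohol (prop-2-yn-1-ol)
Product: 2 triisopropyl(prop-2-yn-1-yloxy)silane
Conditions: TIPSCl, imidazole, CH2Cl2, 0 °C to rt
Reagents that add atoms: chlorotriisopropylsilane, CC(C)[Si](Cl)(C(C)C)C(C)C
Why: Imidazole-promoted O-silylation of an unhindered primary alcohol is routine, and TIPS is chosen because it should outlast aqueous amine, sulfide, mild acid and n-BuLi while giving every later polyyne a bulky, non-polar end cap.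

Step 2
Reactants: 2 triisopropyl(prop-2-yn-1-yloxy)silane
Product: 3 [(3-bromoprop-2-yn-1-yl)oxy]triisopropylsilane
Conditions: NBS, AgNO3 (cat.), acetone, rt, dark
Reagents that add atoms: N-bromosuccinimide, O=C1CCC(=O)N1Br
Why: AgNO3-catalysed electrophilic bromination of a terminal alkyne with NBS runs through the silver acetylide under neutral conditions that leave the silyl ether alone.

Step 3
Reactants: 4 1,4-bis(trimethylsilyl)buta-1,3-diyne
Product: 6 buta-1,3-diyn-1-yl(trimethyl)silane, via lithium diynide 5 (not isolated)
Conditions: MeLi·LiBr (1 equiv), Et2O, 0 °C to rt; then sat. aq. NH4Cl, 0 °C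
Reagents that add atoms: none
Why: Selective mono-protiodesilylation: MeLi attacks one silicon and expels the diynyl anion 5, whose charge shuts down attack at the second C–Si bond, and buffered protonation gives the volatile diyne 6, which is kept as an ethereal solution.

Step 4
Reactants: 3 [(3-bromoprop-2-yn-1-yl)oxy]triisopropylsilane; 6 buta-1,3-diyn-1-yl(trimethyl)silane
Product: 7 triisopropyl{[7-(trimethylsilyl)hepta-2,4,6-triyn-1-yl]oxy}silane
Conditions: CuCl (cat.), NH2OH·HCl (cat.), n-BuNH2, CH2Cl2, 0 °C, slow addition of 3
Reagents that add atoms: none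
Why: Cadiot–Chodkiewicz coupling, in which the copper acetylide of the acidic diyne 6 displaces bromide from 3, hydroxylamine holds copper in the monovalent state against Glaser homocoupling, and the nearly water-free medium at 0 °C spares the C–SiMe3 bond.

Step 5
Reactants: 8 3,3-diethoxyprop-1-yne
Product: 9 3-bromo-1,1-diethoxyprop-2-yne
Conditions: NBS, AgNO3 (cat.), acetone, rt, dark
Reagents that add atoms: N-bromosuccinimide, O=C1CCC(=O)N1Br
Why: The same AgNO3-catalysed NBS bromination of a terminal alkyne applies, and the neutral, non-aqueous medium does not touch the acetal.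

Step 6
Reactants: 7 triisopropyl{[7-(trimethylsilyl)hepta-2,4,6-triyn-1-yl]oxy}silane; 9 3-bromo-1,1-diethoxyprop-2-yne
Product: 11 [(10,10-diethoxydeca-2,4,6,8-tetrayn-1-yl)oxy]triisopropylsilane, via terminal triyne 10 (not isolated)
Conditions: K2CO3 (cat.), MeOH/THF, 0 °C; then CuCl (cat.), NH2OH·HCl (cat.), n-BuNH2, slow addition of 9, 0 °C, dark
Reagents that add atoms: none
Why: Carbonate-catalysed methanolysis of the C–SiMe3 bond and a Cadiot–Chodkiewicz coupling in the same flask let the fragile terminal triyne 10 serve at once as the acidic partner for the simple bromoalkyne 9, the polarity that favours cross- over homocoupling, while O-TIPS and acetal tolerate both basic stages.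

Step 7
Reactants: 11 [(10,10-diethoxydeca-2,4,6,8-tetrayn-1-yl)oxy]triisopropylsilane
Product: 13 {[5'-(diethoxymethyl)-2,2'-bithiophen-5-yl]methoxy}triisopropylsilane, via thienyl-diyne 12 (not isolated)
Conditions: Na2S·9H2O (excess), degassed THF/EtOH/H2O, slow addition of dilute 11 at 0 °C, then 50 °C, Ar, dark
Reagents that add atoms: sodium sulfide nonahydrate, O.O.O.O.O.O.O.O.O.[Na+].[Na+].[S-2]
Why: Hydrosulfide adds anti to a chain-end sp carbon, most likely C9 beside the inductively withdrawing acetal (C2 is screened by the TIPS group), since only end attack lets the developing carbanion spread over all three remaining triple bonds, and water protonates it to a (Z)-enynethiolate whose sulfur sits cis to the next alkyne. That thiolate closes ring A in a 5-endo-dig mode onto C6, and protonation of the thienyl anion gives the aromatic ring of 12 at once, so no tautomerisation step is involved. The thienyl-conjugated diyne left in 12 takes up a second hydrosulfide at C2 or C5 (both productive) and a second 5-endo-dig closure forms ring B, which needs the warming stage because a diyne is less electrophilic than a tetrayne. The closest known reaction type is the sulfide cyclisation of conjugated 1,3-diynes to 2,5-disubstituted thiophenes, which also operates on longer polyynes. No stereocentre is created; the selectivity required is attack at the chain ends rather than at C4 or C7, which would stop at a 2,5-dialkynylthiophene, and it is secured by the longer charge delocalisation and by the oxygen-bearing carbons at both termini, while attack from either end converges on 13. Slow addition of dilute 11 to excess sulfide keeps thiolate intermediates from adding to a second polyyne, and acetal and TIPS ether are indifferent to the basic medium.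

Step 8
Reactants: 13 {[5'-(diethoxymethyl)-2,2'-bithiophen-5-yl]methoxy}triisopropylsilane
Product: 14 5'-{[(triisopropylsilyl)oxy]methyl}-2,2'-bithiophene-5-carbaldehyde
Conditions: pyridinium p-toluenesulfonate (cat.), acetone/H2O, rt
Reagents that add atoms: water, O
Why: Acid-catalysed acetal hydrolysis is very fast here because the bithienyl unit stabilises the oxocarbenium ion, so a weak pyridinium acid suffices and the TIPS ether should stay in place.

Step 9
Reactants: 14 5'-{[(triisopropylsilyl)oxy]methyl}-2,2'-bithiophene-5-carbaldehyde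
Product: 15 [(5'-ethynyl-2,2'-bithiophen-5-yl)methoxy]triisopropylsilane
Conditions: dimethyl (1-diazo-2-oxopropyl)phosphonate, K2CO3, MeOH/THF, 0 °C to rt
Reagents that add atoms: dimethyl (1-diazo-2-oxopropyl)phosphonate, CC(=O)C(=[N+]=[N-])P(=O)(OC)OC
Why: Seyferth–Gilbert homologation in the Ohira–Bestmann variant: methanolysis frees the diazomethylphosphonate anion, which olefinates the non-enolisable aldehyde, and loss of N2 with a 1,2-hydrogen shift in the alkylidene carbene gives the terminal alkyne under conditions harmless to the silyl ether.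

Step 10
Reactants: 15 [(5'-ethynyl-2,2'-bithiophen-5-yl)methoxy]triisopropylsilane; 16 oxirane
Product: 18 4-(5'-{[(triisopropylsilyl)oxy]methyl}-2,2'-bithiophen-5-yl)but-3-yn-1-ol, via lithium acetylide 17 (not isolated)
Conditions: n-BuLi, THF, −78 °C; BF3·OEt2, then 16 (THF solution), −78 °C; H2O quench
Reagents that add atoms: none
Why: Yamaguchi–Hirao alkynylation, the BF3-assisted SN2 opening of an epoxide by a lithium acetylide, is reliable for aryl acetylides; the alkyne C–H is the only acidic site because both thiophene α-positions are substituted, and symmetrical oxirane poses no regiochemical question.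

Step 11
Reactants: 18 4-(5'-{[(triisopropylsilyl)oxy]methyl}-2,2'-bithiophen-5-yl)but-3-yn-1-ol
Product: 19 4-[5'-(hydroxymethyl)-2,2'-bithiophen-5-yl]but-3-yn-1-ol
Conditions: Bu4NF, THF, 0 °C to rt
Reagents that add atoms: none
Why: Fluoride-induced Si–O cleavage driven by the strong Si–F bond frees the thienylmethanol without affecting the alkyne or the rings.

Step 12
Reactants: 19 4-[5'-(hydroxymethyl)-2,2'-bithiophen-5-yl]but-3-yn-1-ol
Product: 20 4-(5'-{[(3-methylbutanoyl)oxy]methyl}-2,2'-bithiophen-5-yl)but-3-yn-1-yl 3-methylbutanoate (target)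
Conditions: 3-methylbutanoic anhydride (2.5 equiv), Et3N, DMAP (cat.), CH2Cl2, 0 °C to rt
Reagents that add atoms: 3-methylbutanoic anhydride, CC(C)CC(=O)OC(=O)CC(C)C
Why: DMAP-catalysed acylation esterifies both primary alcohols in one operation, and the basic, chloride-free medium avoids ionisation at the acid-sensitive thienylmethyl position.

Compound list
1 | propargyl alcohol | C#CCO | starting material
2 | triisopropyl(prop-2-yn-1-yloxy)silane | C#CCO[Si](C(C)C)(C(C)C)C(C)C | intermediate
3 | [(3-bromoprop-2-yn-1-yl)oxy]triisopropylsilane | BrC#CCO[Si](C(C)C)(C(C)C)C(C)C | intermediate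
4 | 1,4-bis(trimethylsilyl)buta-1,3-diyne | C[Si](C)(C)C#CC#C[Si](C)(C)C | starting material
5 | lithium 4-(trimethylsilyl)buta-1,3-diyn-1-ide | [Li]C#CC#C[Si](C)(C)C | intermediate
6 | buta-1,3-diyn-1-yl(trimethyl)silane | C#CC#C[Si](C)(C)C | intermediate
7 | triisopropyl{[7-(trimethylsilyl)hepta-2,4,6-triyn-1-yl]oxy}silane | C[Si](C)(C)C#CC#CC#CCO[Si](C(C)C)(C(C)C)C(C)C | intermediate
8 | 3,3-diethoxyprop-1-yne | C#CC(OCC)OCC | starting material
9 | 3-bromo-1,1-diethoxyprop-2-yne | BrC#CC(OCC)OCC | intermediate
10 | (hepta-2,4,6-triyn-1-yloxy)triisopropylsilane | C#CC#CC#CCO[Si](C(C)C)(C(C)C)C(C)C | intermediate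
11 | [(10,10-diethoxydeca-2,4,6,8-tetrayn-1-yl)oxy]triisopropylsilane (O-TIPS ether of 10,10-diethoxydeca-2,4,6,8-tetrayn-1-ol) | CCOC(OCC)C#CC#CC#CC#CCO[Si](C(C)C)(C(C)C)C(C)C | intermediate
12 | ({5-[5-(diethoxymethyl)thiophen-2-yl]penta-2,4-diyn-1-yl}oxy)triisopropylsilane | CCOC(OCC)c1ccc(C#CC#CCO[Si](C(C)C)(C(C)C)C(C)C)s1 | intermediate
13 | {[5'-(diethoxymethyl)-2,2'-bithiophen-5-yl]methoxy}triisopropylsilane (O-TIPS ether of [5'-(diethoxymethyl)-2,2'-bithiophen-5-yl]methanol) | CCOC(OCC)c1ccc(-c2ccc(CO[Si](C(C)C)(C(C)C)C(C)C)s2)s1 | intermediate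
14 | 5'-{[(triisopropylsilyl)oxy]methyl}-2,2'-bithiophene-5-carbaldehyde | O=Cc1ccc(-c2ccc(CO[Si](C(C)C)(C(C)C)C(C)C)s2)s1 | intermediate
15 | [(5'-ethynyl-2,2'-bithiophen-5-yl)methoxy]triisopropylsilane | C#Cc1ccc(-c2ccc(CO[Si](C(C)C)(C(C)C)C(C)C)s2)s1 | intermediate
16 | oxirane | C1CO1 | starting material
17 | lithium acetylide of 15 | [Li]C#Cc1ccc(-c2ccc(CO[Si](C(C)C)(C(C)C)C(C)C)s2)s1 | intermediate
18 | 4-(5'-{[(triisopropylsilyl)oxy]methyl}-2,2'-bithiophen-5-yl)but-3-yn-1-ol | OCCC#Cc1ccc(-c2ccc(CO[Si](C(C)C)(C(C)C)C(C)C)s2)s1 | intermediate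
19 | 4-[5'-(hydroxymethyl)-2,2'-bithiophen-5-yl]but-3-yn-1-ol | OCCC#Cc1ccc(-c2ccc(CO)s2)s1 | intermediate
20 | 4-(5'-{[(3-methylbutanoyl)oxy]methyl}-2,2'-bithiophen-5-yl)but-3-yn-1-yl 3-methylbutanoate | CC(C)CC(=O)OCCC#Cc1ccc(-c2ccc(COC(=O)CC(C)C)s2)s1 | target

Total step count: 12.
Longest linear sequence: 10 steps (1 → 2 → 3 → 7 → 11 → 13 → 14 → 15 → 18 → 19 → 20, that is steps 1, 2, 4, 6–12). Steps 3 and 5 are side branches.

Steps most likely to fail

1. Step 7.
- **Risk:** Sulfide may attack an inner alkyne carbon. The base may isomerise the acetal terminus from propargyl to allene. Thiolates may add intermolecularly and polymerise the tetrayne before both rings close.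
- **Fallback:** Only one ring is stitched, on a robust diyne, and the other ring is bought. Setting out from 3, Cadiot–Chodkiewicz coupling with commercial 2-ethynylthiophene (CuCl cat., NH2OH·HCl, n-BuNH2, 0 °C) should give triisopropyl{[5-(thiophen-2-yl)penta-2,4-diyn-1-yl]oxy}silane F1. Na2S·9H2O in warm DMF should close this single diyne to (2,2'-bithiophen-5-ylmethoxy)triisopropylsilane F2. Lithiation of the only free α-position with n-BuLi (THF, −78 °C) and a DMF quench comes back to the route at aldehyde 14.

2. Step 6.
- **Risk:** The terminal triyne may decay before it couples. Halogen–copper exchange may lead to homocoupling. The primary amine may add to the finished tetrayne.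
- **Fallback:** The coupling polarity is reversed, so that no terminal triyne ever exists. Setting out from 7, desilylative bromination with NBS and AgF in MeCN in the dark should give [(7-bromohepta-2,4,6-triyn-1-yl)oxy]triisopropylsilane F3. This is used as a solution and cross-coupled with the commercial terminal alkyne 8 under PdCl2(PPh3)2/CuI catalysis in i-Pr2NH/THF (Sonogashira-type alkynyl–alkynyl coupling), coming back at 11. The bromination of 8 then becomes unnecessary.

3. Step 10.
- **Risk:** The Lewis acid may ionise the thienylmethyl C–O bond. Oxirane may oligomerise faster than the acetylide captures it. Conversion may stay incomplete.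
- **Fallback:** The two carbons arrive through a copper carbene, with no Lewis acid and no strong base. Setting out from 15, CuI-catalysed coupling with ethyl diazoacetate in MeCN at rt should give ethyl 4-(5'-{[(triisopropylsilyl)oxy]methyl}-2,2'-bithiophen-5-yl)but-3-ynoate F4. Reduction with i-Bu2AlH in CH2Cl2 (−78 °C to 0 °C) comes back at 18.

Further compounds
F1 | step 7 | triisopropyl{[5-(thiophen-2-yl)penta-2,4-diyn-1-yl]oxy}silane | CC(C)[Si](OCC#CC#Cc1cccs1)(C(C)C)C(C)C
F2 | step 7 | (2,2'-bithiophen-5-ylmethoxy)triisopropylsilane | CC(C)[Si](OCc1ccc(-c2cccs2)s1)(C(C)C)C(C)C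
F3 | step 6 | [(7-bromohepta-2,4,6-triyn-1-yl)oxy]triisopropylsilane | BrC#CC#CC#CCO[Si](C(C)C)(C(C)C)C(C)C
F4 | step 10 | ethyl 4-(5'-{[(triisopropylsilyl)oxy]methyl}-2,2'-bithiophen-5-yl)but-3-ynoate | CCOC(=O)CC#Cc1ccc(-c2ccc(CO[Si](C(C)C)(C(C)C)C(C)C)s2)s1
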